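**Retrosynthetic overview**

- The strategy rests on the Z-trisubstituted C2''=C3'' alkene of the C8 side chain (C1'' benzylic CH2, C2'' CH, C3'' C(CH3), C4'' CH2OH). C4'' lies cis to C1'' and within reach of O7 on ring A, so C4'' can be held on O7 as a lactone carbonyl.
- C2''=C3'' is disconnected by ring-closing metathesis of a 7-O-methacrylate with an 8-allyl group. The resulting seven-membered lactone can only hold a cis alkene and is opened by hydride to the Z-allylic alcohol.
- Ring B and the C2 stereocentre come from an asymmetric rhodium-catalysed conjugate arylation of an 8-allyl-7-alkoxychromone (C2–C1' bond).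
- The C8 allyl group comes from an aromatic Claisen rearrangement of 7-allyloxychromone.
- Ring order: rings A and C are bought as the chromone, ring B is attached, then the temporary seven-membered lactone is closed and opened again.

Key step: step 9

Assumption: the sense of induction in the rhodium-catalysed arylation is taken from the cyclic-enone model, under which the (S,S) diene ligand should give the (2S) flavanone. If the sense proved to be the reverse, the (R,R) ligand would be used.

**Route**

Step 1
Reactants: 1 7-hydroxychromone; 2 allyl bromide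
Product: 3 7-(allyloxy)chromone
Conditions: K2CO3, acetone, reflux
Reagents that add atoms: allyl bromide (2), C=CCBr
Why: Williamson ether synthesis, in which the acidic 7-OH is deprotonated by carbonate and alkylated by SN2 displacement while the chromone ring tolerates the mild base.

Step 2
Reactants: 3 7-(allyloxy)chromone
Product: 5 8-allyl-7-hydroxychromone, via ortho-dienone 4 (not isolated)
Conditions: N,N-diethylaniline, 200 °C, sealed vessel, argon
Reagents that add atoms: none
Why: Aromatic Claisen rearrangement, whose [3,3] shift should go to C8 rather than C6 because the C7–C8 bond of the benzopyranone has the higher double-bond character, followed by tautomerisation of the dienone to the phenol.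

Step 3
Reactants: 5 8-allyl-7-hydroxychromone; 6 4-methoxybenzyl chloride
Product: 7 8-allyl-7-[(4-methoxybenzyl)oxy]chromone
Conditions: K2CO3, n-Bu4NI (cat.), DMF, rt
Reagents that add atoms: 4-methoxybenzyl chloride (6), COc1ccc(CCl)cc1
Why: Williamson etherification that masks the phenol with a group which survives the aqueous arylation and can later be removed by acid without touching aryl silyl ethers or the allyl group.

Step 4
Reactants: 8 4-bromocatechol; 9 tert-butyldimethylsilyl chloride
Product: 10 4-bromo-1,2-bis(tert-butyldimethylsilyloxy)benzene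
Conditions: TBSCl (2.3 equiv), imidazole, DMF, rt
Reagents that add atoms: tert-butyldimethylsilyl chloride (9), CC(C)(C)[Si](C)(C)Cl
Why: Imidazole-promoted silylation of both phenols, a standard protection of catechols.

Step 5
Reactants: 10 4-bromo-1,2-bis(tert-butyldimethylsilyloxy)benzene; 11 triisopropyl borate
Product: 14 3,4-bis(tert-butyldimethylsilyloxy)phenylboronic acid, via aryllithium 12 (not isolated), via lithium aryltriisopropoxyborate 13 (not isolated)
Conditions: n-BuLi, THF, −78 °C; then B(Oi-Pr)3, −78 °C → rt; then 1 M HCl, 0 °C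
Reagents that add atoms: triisopropyl borate (11), CC(C)OB(OC(C)C)OC(C)C; water, O
Why: Lithium–bromine exchange followed by borylation and hydrolysis, in which the aryllithium sits meta and para to the silyloxy groups so that no silyl migration to carbon is possible.

Step 6
Reactants: 7 8-allyl-7-[(4-methoxybenzyl)oxy]chromone; 14 3,4-bis(tert-butyldimethylsilyloxy)phenylboronic acid
Product: 15 (2S)-8-allyl-2-[3,4-bis(tert-butyldimethylsilyloxy)phenyl]-7-[(4-methoxybenzyl)oxy]chroman-4-one
Conditions: [RhCl(C2H4)2]2 (2.5 mol %), (1S,4S)-2,5-diphenylbicyclo[2.2.2]octa-2,5-diene (5.5 mol %), KOH (10 mol %), 14 (2.5 equiv), dioxane/H2O 10:1, 40 °C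
Reagents that add atoms: 3,4-bis(tert-butyldimethylsilyloxy)phenylboronic acid (14), OB(O)c1ccc(O[Si](C)(C)C(C)(C)C)c(O[Si](C)(C)C(C)(C)C)c1
Why: Hayashi–Miyaura asymmetric conjugate addition, in which an aryl complex of monovalent rhodium carrying the C2-symmetric chiral diene should add the aryl group to C2 of the chromone on the face that gives (2S) and water protonates the rhodium enolate, so the ligand sets the C2 stereocentre.

Step 7
Reactants: 15 (2S)-8-allyl-2-[3,4-bis(tert-butyldimethylsilyloxy)phenyl]-7-[(4-methoxybenzyl)oxy]chroman-4-one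
Product: 16 (2S)-8-allyl-2-[3,4-bis(tert-butyldimethylsilyloxy)phenyl]-7-hydroxychroman-4-one
Conditions: CF3CO2H (10 equiv), anisole (5 equiv), CH2Cl2, 0 °C
Reagents that add atoms: none
Why: Acidolysis of the 4-methoxybenzyl ether, made easy by the electron-poor phenol leaving group, with Friedel–Crafts capture of the benzyl cation by anisole, while aryl silyl ethers, the allyl group and the flavanone should survive brief cold acid.

Step 8
Reactants: 16 (2S)-8-allyl-2-[3,4-bis(tert-butyldimethylsilyloxy)phenyl]-7-hydroxychroman-4-one; 17 methacryloyl chloride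
Product: 18 (2S)-8-allyl-2-[3,4-bis(tert-butyldimethylsilyloxy)phenyl]-4-oxochroman-7-yl 2-methylprop-2-enoate
Conditions: methacryloyl chloride (1.3 equiv), Et3N, DMAP (cat.), CH2Cl2, −20 → 0 °C
Reagents that add atoms: methacryloyl chloride (17), C=C(C)C(=O)Cl
Why: DMAP-catalysed O-acylation of the phenol, run cold and briefly so that the amine base does not open the flavanone by retro-oxa-Michael reaction.

Step 9
Reactants: 18 (2S)-8-allyl-2-[3,4-bis(tert-butyldimethylsilyloxy)phenyl]-4-oxochroman-7-yl 2-methylprop-2-enoate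
Product: 19 the (2S)-flavanone bis-silyl ether whose O7 and C8 are bridged by –C(=O)–C(CH3)=CH–CH2– (carbonyl on O7, CH2 on C8), a fused 3-methyl-1-benzoxepin-2(5H)-one with a ring-cis alkene
Conditions: second-generation Grubbs catalyst RuCl2(H2IMes)(PCy3)(=CHPh) (10 mol % in two portions), 1,4-benzoquinone (20 mol %), degassed toluene, 0.005 M, 80 °C, argon sparge
Reagents that add atoms: none
Why: Ring-closing olefin metathesis, in which the catalyst should initiate at the unhindered terminal alkene of the C8 allyl group to give a ruthenium alkylidene that undergoes intramolecular [2+2] cycloaddition with the 1,1-disubstituted methacrylate alkene and cycloreversion, ethene being lost irreversibly. The closest known reaction type is the ring-closing metathesis of aryl acrylates and methacrylates bearing an ortho alkenyl group to coumarins and benzo-fused unsaturated lactones. The seven-membered ring (C7, O7, C4'', C3'', C2'', C1'', C8) is closed by forming its C2''=C3'' bond between two chains held ortho to each other on ring A, and high dilution favours this closure over cross-metathesis between allyl groups. No stereocentre is formed, and the alkene geometry is set by the ring, because a seven-membered ring cannot hold a trans double bond and C4'' must therefore end cis to C1''. The selectivity needed is closure before any migration of the allyl double bond, which would lead to a six-membered coumarin-type ring with loss of propene, and 1,4-benzoquinone is added to suppress the ruthenium hydrides that cause such migration. The C4 ketone, the C2 stereocentre and the aryl silyl ethers should be inert to the ruthenium alkylidene.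

Step 10
Reactants: 19 the seven-membered lactone
Product: 20 (2S,4RS)-2-[3,4-bis(tert-butyldimethylsilyloxy)phenyl]-8-[(2Z)-4-hydroxy-3-methylbut-2-en-1-yl]chromane-4,7-diol (mixture of C4 epimers)
Conditions: i-Bu2AlH (5 equiv), CH2Cl2, −78 → −20 °C; aq. KNaC4H4O6 (potassium sodium tartrate) work-up
Reagents that add atoms: none
Why: Aluminium hydride 1,2-reduction of the aryl lactone to the primary allylic alcohol and the free phenol without touching the alkene geometry, with unavoidable reduction of the C4 ketone to a carbinol whose configuration does not matter because it is reoxidised in step 12.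

Step 11
Reactants: 20 the triol; 9 tert-butyldimethylsilyl chloride
Product: 21 (2S,4RS)-2-[3,4-bis(tert-butyldimethylsilyloxy)phenyl]-7-(tert-butyldimethylsilyloxy)-8-[(2Z)-4-(tert-butyldimethylsilyloxy)-3-methylbut-2-en-1-yl]chroman-4-ol
Conditions: TBSCl (2.2 equiv), imidazole, CH2Cl2/DMF, 0 °C
Reagents that add atoms: tert-butyldimethylsilyl chloride (9), CC(C)(C)[Si](C)(C)Cl
Why: Selective silylation, in which the phenol and the primary allylic alcohol should react much faster with the bulky silyl chloride than the secondary benzylic C4 carbinol.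

Step 12
Reactants: 21 the tetrasilylated chroman-4-ol
Product: 22 (2S)-2-[3,4-bis(tert-butyldimethylsilyloxy)phenyl]-7-(tert-butyldimethylsilyloxy)-8-[(2Z)-4-(tert-butyldimethylsilyloxy)-3-methylbut-2-en-1-yl]chroman-4-one
Conditions: Dess–Martin periodinane (1,1,1-triacetoxy-1,1-dihydro-1,2-benziodoxol-3(1H)-one), pyridine, CH2Cl2, 0 °C → rt
Reagents that add atoms: none
Why: Dess–Martin oxidation of the only free hydroxyl back to the C4 ketone under buffered, non-basic conditions that should leave the silyl ethers, the Z-alkene and the C2 stereocentre untouched.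

Step 13
Reactants: 22 the tetrasilylated flavanone
Product: 23 (2S)-2-(3,4-dihydroxyphenyl)-7-hydroxy-8-[(2Z)-4-hydroxy-3-methylbut-2-en-1-yl]chroman-4-one (CNP0205253.2)
Conditions: HF·pyridine (excess), pyridine, THF, 0 °C → rt
Reagents that add atoms: none
Why: Fluoride-driven desilylation of the three aryl silyl ethers and the primary allylic silyl ether under weakly acidic buffered conditions, which avoids the base-induced ring opening that would racemise C2.

**Compound list**

1 | 7-hydroxychromone (7-hydroxy-4H-chromen-4-one) | O=c1ccoc2cc(O)ccc12 | starting material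
2 | allyl bromide | C=CCBr | starting material
3 | 7-(allyloxy)chromone | O=c1ccoc2cc(OCC=C)ccc12 | intermediate
4 | 8-allyl-8H-chromene-4,7-dione (ortho-dienone of the Claisen rearrangement) | C=CCC1C(=O)C=CC2=C1OC=CC2=O | intermediate
5 | 8-allyl-7-hydroxychromone | O=c1ccoc2c(CC=C)c(O)ccc12 | intermediate
6 | 4-methoxybenzyl chloride | COc1ccc(CCl)cc1 | starting material
7 | 8-allyl-7-[(4-methoxybenzyl)oxy]chromone | O=c1ccoc2c(CC=C)c(OCc3ccc(OC)cc3)ccc12 | intermediate
8 | 4-bromocatechol | Oc1ccc(Br)cc1O | starting material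
9 | tert-butyldimethylsilyl chloride | CC(C)(C)[Si](C)(C)Cl | starting material
10 | 4-bromo-1,2-bis(tert-butyldimethylsilyloxy)benzene | CC(C)(C)[Si](C)(C)Oc1ccc(Br)cc1O[Si](C)(C)C(C)(C)C | intermediate
11 | triisopropyl borate | CC(C)OB(OC(C)C)OC(C)C | starting material
12 | 3,4-bis(tert-butyldimethylsilyloxy)phenyllithium | [Li]c1ccc(O[Si](C)(C)C(C)(C)C)c(O[Si](C)(C)C(C)(C)C)c1 | intermediate
13 | lithium [3,4-bis(tert-butyldimethylsilyloxy)phenyl]triisopropoxyborate | [Li+].CC(C)O[B-](OC(C)C)(OC(C)C)c1ccc(O[Si](C)(C)C(C)(C)C)c(O[Si](C)(C)C(C)(C)C)c1 | intermediate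
14 | 3,4-bis(tert-butyldimethylsilyloxy)phenylboronic acid | OB(O)c1ccc(O[Si](C)(C)C(C)(C)C)c(O[Si](C)(C)C(C)(C)C)c1 | intermediate
15 | (2S)-8-allyl-2-[3,4-bis(tert-butyldimethylsilyloxy)phenyl]-7-[(4-methoxybenzyl)oxy]chroman-4-one | C=CCc1c(OCc3ccc(OC)cc3)ccc2c1O[C@H](c1ccc(O[Si](C)(C)C(C)(C)C)c(O[Si](C)(C)C(C)(C)C)c1)CC2=O | intermediate
16 | (2S)-8-allyl-2-[3,4-bis(tert-butyldimethylsilyloxy)phenyl]-7-hydroxychroman-4-one | C=CCc1c(O)ccc2c1O[C@H](c1ccc(O[Si](C)(C)C(C)(C)C)c(O[Si](C)(C)C(C)(C)C)c1)CC2=O | intermediate
17 | methacryloyl chloride | C=C(C)C(=O)Cl | starting material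
18 | (2S)-8-allyl-2-[3,4-bis(tert-butyldimethylsilyloxy)phenyl]-4-oxochroman-7-yl 2-methylprop-2-enoate | C=CCc1c(OC(=O)C(C)=C)ccc2c1O[C@H](c1ccc(O[Si](C)(C)C(C)(C)C)c(O[Si](C)(C)C(C)(C)C)c1)CC2=O | intermediate
19 | (2S)-flavanone bis-silyl ether fused across O7–C8 to a 3-methyl-1-benzoxepin-2(5H)-one ring (ring-cis alkene) | CC1=CCc2c(OC1=O)ccc3c2O[C@H](c2ccc(O[Si](C)(C)C(C)(C)C)c(O[Si](C)(C)C(C)(C)C)c2)CC3=O | intermediate
20 | (2S,4RS)-2-[3,4-bis(tert-butyldimethylsilyloxy)phenyl]-8-[(2Z)-4-hydroxy-3-methylbut-2-en-1-yl]chromane-4,7-diol | C/C(=C/Cc1c(O)ccc2c1O[C@H](c1ccc(O[Si](C)(C)C(C)(C)C)c(O[Si](C)(C)C(C)(C)C)c1)CC2O)CO | intermediate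
21 | (2S,4RS)-2-[3,4-bis(tert-butyldimethylsilyloxy)phenyl]-7-(tert-butyldimethylsilyloxy)-8-[(2Z)-4-(tert-butyldimethylsilyloxy)-3-methylbut-2-en-1-yl]chroman-4-ol | C/C(=C/Cc1c(O[Si](C)(C)C(C)(C)C)ccc2c1O[C@H](c1ccc(O[Si](C)(C)C(C)(C)C)c(O[Si](C)(C)C(C)(C)C)c1)CC2O)CO[Si](C)(C)C(C)(C)C | intermediate
22 | (2S)-2-[3,4-bis(tert-butyldimethylsilyloxy)phenyl]-7-(tert-butyldimethylsilyloxy)-8-[(2Z)-4-(tert-butyldimethylsilyloxy)-3-methylbut-2-en-1-yl]chroman-4-one | C/C(=C/Cc1c(O[Si](C)(C)C(C)(C)C)ccc2c1O[C@H](c1ccc(O[Si](C)(C)C(C)(C)C)c(O[Si](C)(C)C(C)(C)C)c1)CC2=O)CO[Si](C)(C)C(C)(C)C | intermediate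
23 | (2S)-2-(3,4-dihydroxyphenyl)-7-hydroxy-8-[(2Z)-4-hydroxy-3-methylbut-2-en-1-yl]chroman-4-one | C/C(=C/Cc1c(O)ccc2c1O[C@H](c1ccc(O)c(O)c1)CC2=O)CO | target

**Step count**

Total steps: 13. Longest linear sequence: 11 steps (steps 1, 2, 3, 6, 7, 8, 9, 10, 11, 12, 13).

**Steps most likely to fail, with fallbacks**

1. Step 9. Closure of the strained seven-membered aryl lactone may be slow. Oligomerisation through the allyl groups, or migration of the allyl double bond followed by a ring-contracting closure, could then take over. The fallback keeps the temporary ring but forms the alkene by olefination instead of metathesis. It sets out from 16. The phenol is esterified with 2-(diethoxyphosphoryl)propanoic acid (EDC·HCl, DMAP, CH2Cl2) to give (2S)-8-allyl-2-[3,4-bis(tert-butyldimethylsilyloxy)phenyl]-4-oxochroman-7-yl 2-(diethoxyphosphoryl)propanoate F1. The allyl group is cleaved with OsO4 (cat.), NaIO4 and 2,6-lutidine in dioxane/H2O to the arylacetaldehyde (2S)-2-[3,4-bis(tert-butyldimethylsilyloxy)phenyl]-4-oxo-8-(2-oxoethyl)chroman-7-yl 2-(diethoxyphosphoryl)propanoate F2. An intramolecular Horner–Wadsworth–Emmons reaction under Masamune–Roush conditions (LiCl, i-Pr2NEt, MeCN, high dilution) should then close the same lactone, and the route is rejoined at 19.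

2. Step 6. Aryl transfer to the electron-rich, C8-substituted chromone may be slow, so that protodeboronation of the electron-rich boronic acid, hydrolysis of the aryl silyl ethers or incomplete facial control erode the outcome. The fallback gives up asymmetric induction. It sets out from 7 and 14, which are coupled with the more reactive achiral [Rh(OH)(cod)]2 in dioxane/H2O to give racemic 8-allyl-2-[3,4-bis(tert-butyldimethylsilyloxy)phenyl]-7-[(4-methoxybenzyl)oxy]chroman-4-one F3. The enantiomers are separated by preparative HPLC on a cellulose tris(3,5-dimethylphenylcarbamate) phase. The (2S) enantiomer is 15, where the route is rejoined, and the (2R)-8-allyl-2-[3,4-bis(tert-butyldimethylsilyloxy)phenyl]-7-[(4-methoxybenzyl)oxy]chroman-4-one F4 is set aside.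

3. Step 11. Discrimination between the C4 carbinol and the two hydroxyls to be silylated may be incomplete, giving silylation at O4 or a hindered O7 left free, and the electron-rich benzylic carbinol may ionise. The fallback avoids the C4 carbinol altogether by masking the ketone before the reduction. It sets out from 19. Soft enolisation (TBSOTf, Et3N, CH2Cl2, −78 → 0 °C, light excluded) should give the C4 silyl enol ether of lactone 19, a (2S)-4-(tert-butyldimethylsilyloxy)-2H-chromene F5. Reduction with i-Bu2AlH (CH2Cl2, −78 °C) then opens only the lactone to (2S)-2-[3,4-bis(tert-butyldimethylsilyloxy)phenyl]-4-(tert-butyldimethylsilyloxy)-8-[(2Z)-4-hydroxy-3-methylbut-2-en-1-yl]-2H-chromen-7-ol F6. HF·pyridine in THF/pyridine removes all silyl groups and releases the ketone, so the route is rejoined at 23 and steps 10 to 12 are not needed.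

**Further compounds**

F1 | step 9 | (2S)-8-allyl-2-[3,4-bis(tert-butyldimethylsilyloxy)phenyl]-4-oxochroman-7-yl 2-(diethoxyphosphoryl)propanoate | C=CCc1c(OC(=O)C(C)P(=O)(OCC)OCC)ccc2c1O[C@H](c1ccc(O[Si](C)(C)C(C)(C)C)c(O[Si](C)(C)C(C)(C)C)c1)CC2=O
F2 | step 9 | (2S)-2-[3,4-bis(tert-butyldimethylsilyloxy)phenyl]-4-oxo-8-(2-oxoethyl)chroman-7-yl 2-(diethoxyphosphoryl)propanoate | O=CCc1c(OC(=O)C(C)P(=O)(OCC)OCC)ccc2c1O[C@H](c1ccc(O[Si](C)(C)C(C)(C)C)c(O[Si](C)(C)C(C)(C)C)c1)CC2=O
F3 | step 6 | racemic 8-allyl-2-[3,4-bis(tert-butyldimethylsilyloxy)phenyl]-7-[(4-methoxybenzyl)oxy]chroman-4-one | C=CCc1c(OCc3ccc(OC)cc3)ccc2c1OC(c1ccc(O[Si](C)(C)C(C)(C)C)c(O[Si](C)(C)C(C)(C)C)c1)CC2=O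
F4 | step 6 | (2R)-8-allyl-2-[3,4-bis(tert-butyldimethylsilyloxy)phenyl]-7-[(4-methoxybenzyl)oxy]chroman-4-one | C=CCc1c(OCc3ccc(OC)cc3)ccc2c1O[C@@H](c1ccc(O[Si](C)(C)C(C)(C)C)c(O[Si](C)(C)C(C)(C)C)c1)CC2=O
F5 | step 11 | C4 silyl enol ether of lactone 19, a (2S)-4-(tert-butyldimethylsilyloxy)-2H-chromene | CC1=CCc2c(OC1=O)ccc3c2O[C@H](c2ccc(O[Si](C)(C)C(C)(C)C)c(O[Si](C)(C)C(C)(C)C)c2)C=C3O[Si](C)(C)C(C)(C)C
F6 | step 11 | (2S)-2-[3,4-bis(tert-butyldimethylsilyloxy)phenyl]-4-(tert-butyldimethylsilyloxy)-8-[(2Z)-4-hydroxy-3-methylbut-2-en-1-yl]-2H-chromen-7-ol | C/C(=C/Cc1c(O)ccc2c1O[C@H](c1ccc(O[Si](C)(C)C(C)(C)C)c(O[Si](C)(C)C(C)(C)C)c1)C=C2O[Si](C)(C)C(C)(C)C)CO
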